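**Retrosynthetic overview**
1. Target 26 comes from its nonamethyl ether 25 by global O-demethylation; 25 comes from a Heck union of vinyl arene 24 (ring A) with aryl bromide 15 (rings B–C), which sets the E-alkene.
2. Each dihydrobenzofuran is disconnected at its O–C2 bond: a 2-(1,2-diarylvinyl)phenol, formed in the flask from a tertiary benzylic alcohol, is closed by a chiral-acid-catalysed hydroalkoxylation that makes the C–O bond and sets C2 and C3.
3. The tertiary alcohols come from 2-hydroxybenzophenones and 4-methoxybenzylmagnesium chloride; the benzophenones come from a Friedel–Crafts acylation (ring C) or from aryl-metal addition to a salicylaldehyde followed by oxidation (rings A and B).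
4. Ring order: C first (from 1 and 2), then B on C-4 of ring C (through aryllithium 9), ring A separately from 16; A is joined to B–C at the end.

**Assumptions and short forms**
- The sense of induction of the new acid catalyst is unknown. A screen will show which antipode of IDPi-1 delivers the (2S,3S) ring and which the (2R,3R) ring.
- IDPi-1 is a BINOL-derived N-triflyl imidodiphosphorimidate with 3,5-bis(trifluoromethyl)phenyl groups in the 3,3'-positions.
- [C] = (2S,3S)-3-(3,5-dimethoxyphenyl)-6-methoxy-2-(4-methoxyphenyl)-2,3-dihydro-1-benzofuran-4-yl.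
- Carbinol centres and alkene geometries that are erased in the following step are carried as mixtures.

**Route**

Step 1
Reactants: 1 1-bromo-3,5-dimethoxybenzene; 2 3,5-dimethoxybenzoyl chloride
Product: 3 (2-bromo-6-hydroxy-4-methoxyphenyl)(3,5-dimethoxyphenyl)methanone
Conditions: AlCl3 (2.5 equiv), CH2Cl2, 0 → 40 °C; ice-water work-up
Reagents that add atoms: none
Why: Friedel–Crafts acylation goes to the position between Br and OMe (para to the second OMe), and excess AlCl3 then cleaves only the methoxy group chelated to the new ketone, which frees the ortho-phenol needed for ring closure.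

Step 2
Reactants: 3 (2-bromo-6-hydroxy-4-methoxyphenyl)(3,5-dimethoxyphenyl)methanone; 4 (4-methoxybenzyl)magnesium chloride
Product: 5 rac-1-(2-bromo-6-hydroxy-4-methoxyphenyl)-1-(3,5-dimethoxyphenyl)-2-(4-methoxyphenyl)ethan-1-ol
Conditions: 4 (2.3 equiv), LaCl3·2LiCl, THF, 0 °C → rt; H2O
Reagents that add atoms: none
Why: Grignard 1,2-addition to a non-enolisable, phenoxide-chelated ketone (the first equivalent deprotonates the phenol); the carbinol centre is erased in step 3, so no stereocontrol is needed.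

Step 3
Reactants: 5 rac-1-(2-bromo-6-hydroxy-4-methoxyphenyl)-1-(3,5-dimethoxyphenyl)-2-(4-methoxyphenyl)ethan-1-ol
Product: 7 (2S,3S)-4-bromo-3-(3,5-dimethoxyphenyl)-6-methoxy-2-(4-methoxyphenyl)-2,3-dihydro-1-benzofuran, via triarylethene 6 (not isolated)
Conditions: IDPi-1 (5 mol %) in the antipode that leads to the (2S,3S) ring, 5 Å MS, CHCl3, 0 °C → rt
Reagents that add atoms: none
Why: Proposed new method: the confined strong acid ionises the tertiary benzylic alcohol to an o-quinone-methide-type cation that loses a proton to the achiral triarylethene 6; the catalyst then protonates the diaryl carbon on one face (this sets C3), and the p-anisyl-stabilised cation at the next carbon is trapped at once by the ortho-OH held in the chiral ion pair, anti to the C3 aryl group, so the C–O bond closes the ring and sets C2 (trans, also the thermodynamic isomer); protonation at the other alkene carbon only returns the starting cation; the closest known reaction types are the chiral Brønsted acid (IDPi) catalysed asymmetric intramolecular hydroalkoxylation of alkenes and the racemic acid-mediated cyclodehydration of 2-(2-hydroxyaryl)-1,2-diarylethanols to trans-2,3-diaryl-2,3-dihydrobenzofurans.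

Step 4
Reactants: 7 (2S,3S)-4-bromo-3-(3,5-dimethoxyphenyl)-6-methoxy-2-(4-methoxyphenyl)-2,3-dihydro-1-benzofuran; 8 4-bromo-2-hydroxybenzaldehyde
Product: 11 (4-bromo-2-hydroxyphenyl)([C])methanol (both carbinol epimers), via aryllithium 9 (not isolated), via sodium phenolate 10 (not isolated)
Conditions: 8, NaH, THF, 0 °C (gives 10); 7, n-BuLi, THF, −78 °C (gives 9); 10 added to 9, −78 → 0 °C; H2O
Reagents that add atoms: none
Why: Br/Li exchange at −78 °C is faster than any deprotonation, and 1,2-addition of the aryllithium to the aldehyde is faster than exchange with the second aryl bromide (the phenol is masked as its sodium salt so it cannot quench 9); the new carbinol centre is oxidised away next and ring C is untouched.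

Step 5
Reactants: 11 (4-bromo-2-hydroxyphenyl)([C])methanol
Product: 12 (4-bromo-2-hydroxyphenyl)([C])methanone
Conditions: activated MnO2 (10 equiv), CH2Cl2, rt
Reagents that add atoms: none
Why: MnO2 oxidation of a doubly benzylic alcohol; the phenol, the aryl bromide and the dihydrobenzofuran C–H bonds are inert to this oxidant.

Step 6
Reactants: 12 (4-bromo-2-hydroxyphenyl)([C])methanone; 4 (4-methoxybenzyl)magnesium chloride
Product: 13 1-(4-bromo-2-hydroxyphenyl)-1-([C])-2-(4-methoxyphenyl)ethan-1-ol (both carbinol epimers)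
Conditions: 4 (2.3 equiv), LaCl3·2LiCl, THF, 0 °C → rt; H2O
Reagents that add atoms: none
Why: Grignard 1,2-addition as in step 2; the carbinol centre is erased in step 7.

Step 7
Reactants: 13 1-(4-bromo-2-hydroxyphenyl)-1-([C])-2-(4-methoxyphenyl)ethan-1-ol
Product: 15 (2R,3R)-6-bromo-3-([C])-2-(4-methoxyphenyl)-2,3-dihydro-1-benzofuran, via triarylethene 14 (not isolated)
Conditions: IDPi-1 (5 mol %) in the antipode that leads to the (2R,3R) ring, 5 Å MS, CHCl3, 0 °C → rt
Reagents that add atoms: none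
Why: Proposed new method: the same dehydration, enantioface-selective protonation and C–O ring closure as in step 3, run with the enantiomeric catalyst so that reagent control gives the (2R,3R) ring B next to the existing (2S,3S) ring C; the five-membered O-closure should outrun the seven-membered Friedel–Crafts closure onto the ring-C aryl group, and the finished ring C, if it opens at all, recloses to the same trans ring before C3 can epimerise; the closest known reaction type is the chiral Brønsted acid (IDPi) catalysed asymmetric intramolecular hydroalkoxylation of alkenes.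

Step 8
Reactants: 16 5-bromo-2-hydroxy-3-methoxybenzaldehyde; 17 (3,5-dimethoxyphenyl)magnesium chloride
Product: 18 rac-4-bromo-2-[(3,5-dimethoxyphenyl)(hydroxy)methyl]-6-methoxyphenol
Conditions: 17 (2.3 equiv), THF, 0 °C → rt; H2O
Reagents that add atoms: none
Why: Grignard addition to a salicylaldehyde (the first equivalent deprotonates the phenol); the aryl bromide is inert to an aryl Grignard at this temperature.

Step 9
Reactants: 18 rac-4-bromo-2-[(3,5-dimethoxyphenyl)(hydroxy)methyl]-6-methoxyphenol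
Product: 19 (5-bromo-2-hydroxy-3-methoxyphenyl)(3,5-dimethoxyphenyl)methanone
Conditions: activated MnO2 (10 equiv), CH2Cl2, rt
Reagents that add atoms: none
Why: MnO2 oxidation of a doubly benzylic alcohol to the 2-hydroxybenzophenone.

Step 10
Reactants: 19 (5-bromo-2-hydroxy-3-methoxyphenyl)(3,5-dimethoxyphenyl)methanone; 4 (4-methoxybenzyl)magnesium chloride
Product: 20 rac-1-(5-bromo-2-hydroxy-3-methoxyphenyl)-1-(3,5-dimethoxyphenyl)-2-(4-methoxyphenyl)ethan-1-ol
Conditions: 4 (2.3 equiv), THF, 0 °C → rt; H2O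
Reagents that add atoms: none
Why: Grignard 1,2-addition to a non-enolisable ketone; the carbinol centre is erased in step 11.

Step 11
Reactants: 20 rac-1-(5-bromo-2-hydroxy-3-methoxyphenyl)-1-(3,5-dimethoxyphenyl)-2-(4-methoxyphenyl)ethan-1-ol
Product: 22 (2S,3S)-5-bromo-3-(3,5-dimethoxyphenyl)-7-methoxy-2-(4-methoxyphenyl)-2,3-dihydro-1-benzofuran, via triarylethene 21 (not isolated)
Conditions: IDPi-1 (5 mol %) in the antipode that leads to the (2S,3S) ring, 5 Å MS, CHCl3, 0 °C → rt
Reagents that add atoms: none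
Why: Proposed new method: the same dehydration, enantioface-selective protonation (sets C3) and C–O ring closure anti to the C3 aryl group (sets C2, trans) as in step 3, with the same catalyst enantiomer; the closest known reaction type is the chiral Brønsted acid (IDPi) catalysed asymmetric intramolecular hydroalkoxylation of alkenes.

Step 12
Reactants: 22 (2S,3S)-5-bromo-3-(3,5-dimethoxyphenyl)-7-methoxy-2-(4-methoxyphenyl)-2,3-dihydro-1-benzofuran; 23 tributyl(vinyl)stannane
Product: 24 (2S,3S)-3-(3,5-dimethoxyphenyl)-5-ethenyl-7-methoxy-2-(4-methoxyphenyl)-2,3-dihydro-1-benzofuran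
Conditions: Pd(PPh3)4 (5 mol %), toluene, 100 °C
Reagents that add atoms: none
Why: Stille coupling of an aryl bromide under neutral conditions; both stereocentres are untouched.

Step 13
Reactants: 24 (2S,3S)-3-(3,5-dimethoxyphenyl)-5-ethenyl-7-methoxy-2-(4-methoxyphenyl)-2,3-dihydro-1-benzofuran; 15 (2R,3R)-6-bromo-3-([C])-2-(4-methoxyphenyl)-2,3-dihydro-1-benzofuran
Product: 25 nonamethyl ether of the target (rings A and B–C joined through an (E)-ethene-1,2-diyl bridge from C-5 of ring A to C-6 of ring B)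
Conditions: Pd(OAc)2 (5 mol %), P(o-tol)3, Et3N, DMF, 100 °C
Reagents that add atoms: none
Why: Mizoroki–Heck reaction; aryl transfer to the terminal alkene carbon and syn β-hydride elimination give the E-stilbene, as in standard stilbenoid syntheses; the six stereocentres are remote and base-stable.

Step 14
Reactants: 25 nonamethyl ether of the target
Product: 26 target CNP0265934.1
Conditions: BCl3 (excess), n-Bu4NI, CH2Cl2, 0 °C → rt; H2O/MeOH work-up
Reagents that add atoms: none
Why: Lewis acid/iodide cleavage of aryl methyl ethers (SN2 at methyl) is milder than BBr3; any reversible opening of an O–C2 bond recloses to the same trans ring without touching C3, and the E-alkene is kept.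

**Compound list**
1 | 1-bromo-3,5-dimethoxybenzene | COc1cc(Br)cc(OC)c1 | starting material
2 | 3,5-dimethoxybenzoyl chloride | COc1cc(cc(OC)c1)C(Cl)=O | starting material
3 | (2-bromo-6-hydroxy-4-methoxyphenyl)(3,5-dimethoxyphenyl)methanone | COc1cc(O)c(C(=O)c2cc(OC)cc(OC)c2)c(Br)c1 | intermediate
4 | (4-methoxybenzyl)magnesium chloride (sold as THF solution) | COc1ccc(C[Mg]Cl)cc1 | starting material
5 | rac-1-(2-bromo-6-hydroxy-4-methoxyphenyl)-1-(3,5-dimethoxyphenyl)-2-(4-methoxyphenyl)ethan-1-ol | COc1ccc(CC(O)(c2cc(OC)cc(OC)c2)c2c(O)cc(OC)cc2Br)cc1 | intermediate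
6 | 3-bromo-2-[1-(3,5-dimethoxyphenyl)-2-(4-methoxyphenyl)ethenyl]-5-methoxyphenol (E/Z mixture) | COc1ccc(C=C(c2cc(OC)cc(OC)c2)c2c(O)cc(OC)cc2Br)cc1 | intermediate
7 | (2S,3S)-4-bromo-3-(3,5-dimethoxyphenyl)-6-methoxy-2-(4-methoxyphenyl)-2,3-dihydro-1-benzofuran | Brc1cc(OC)cc2c1[C@H](c1cc(OC)cc(OC)c1)[C@@H](c1ccc(OC)cc1)O2 | intermediate
8 | 4-bromo-2-hydroxybenzaldehyde | O=Cc1ccc(Br)cc1O | starting material
9 | [(2S,3S)-3-(3,5-dimethoxyphenyl)-6-methoxy-2-(4-methoxyphenyl)-2,3-dihydro-1-benzofuran-4-yl]lithium | [Li]c1cc(OC)cc2c1[C@H](c1cc(OC)cc(OC)c1)[C@@H](c1ccc(OC)cc1)O2 | intermediate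
10 | sodium 5-bromo-2-formylphenolate | [Na+].[O-]c1cc(Br)ccc1C=O | intermediate
11 | (4-bromo-2-hydroxyphenyl)[(2S,3S)-3-(3,5-dimethoxyphenyl)-6-methoxy-2-(4-methoxyphenyl)-2,3-dihydro-1-benzofuran-4-yl]methanol (both carbinol epimers) | OC(c1ccc(Br)cc1O)c1cc(OC)cc2c1[C@H](c1cc(OC)cc(OC)c1)[C@@H](c1ccc(OC)cc1)O2 | intermediate
12 | (4-bromo-2-hydroxyphenyl)[(2S,3S)-3-(3,5-dimethoxyphenyl)-6-methoxy-2-(4-methoxyphenyl)-2,3-dihydro-1-benzofuran-4-yl]methanone | O=C(c1ccc(Br)cc1O)c1cc(OC)cc2c1[C@H](c1cc(OC)cc(OC)c1)[C@@H](c1ccc(OC)cc1)O2 | intermediate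
13 | 1-(4-bromo-2-hydroxyphenyl)-1-[(2S,3S)-3-(3,5-dimethoxyphenyl)-6-methoxy-2-(4-methoxyphenyl)-2,3-dihydro-1-benzofuran-4-yl]-2-(4-methoxyphenyl)ethan-1-ol (both carbinol epimers) | COc1ccc(CC(O)(c2ccc(Br)cc2O)c2cc(OC)cc3c2[C@H](c2cc(OC)cc(OC)c2)[C@@H](c2ccc(OC)cc2)O3)cc1 | intermediate
14 | 5-bromo-2-{1-[(2S,3S)-3-(3,5-dimethoxyphenyl)-6-methoxy-2-(4-methoxyphenyl)-2,3-dihydro-1-benzofuran-4-yl]-2-(4-methoxyphenyl)ethenyl}phenol (E/Z mixture) | COc1ccc(C=C(c2ccc(Br)cc2O)c2cc(OC)cc3c2[C@H](c2cc(OC)cc(OC)c2)[C@@H](c2ccc(OC)cc2)O3)cc1 | intermediate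
15 | (2R,3R)-6-bromo-3-[(2S,3S)-3-(3,5-dimethoxyphenyl)-6-methoxy-2-(4-methoxyphenyl)-2,3-dihydro-1-benzofuran-4-yl]-2-(4-methoxyphenyl)-2,3-dihydro-1-benzofuran | Brc1ccc2c(c1)O[C@@H](c1ccc(OC)cc1)[C@@H]2c1cc(OC)cc2c1[C@H](c1cc(OC)cc(OC)c1)[C@@H](c1ccc(OC)cc1)O2 | intermediate
16 | 5-bromo-2-hydroxy-3-methoxybenzaldehyde | COc1cc(Br)cc(C=O)c1O | starting material
17 | (3,5-dimethoxyphenyl)magnesium chloride (sold as THF solution) | COc1cc([Mg]Cl)cc(OC)c1 | starting material
18 | rac-4-bromo-2-[(3,5-dimethoxyphenyl)(hydroxy)methyl]-6-methoxyphenol | COc1cc(cc(OC)c1)C(O)c1cc(Br)cc(OC)c1O | intermediate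
19 | (5-bromo-2-hydroxy-3-methoxyphenyl)(3,5-dimethoxyphenyl)methanone | COc1cc(cc(OC)c1)C(=O)c1cc(Br)cc(OC)c1O | intermediate
20 | rac-1-(5-bromo-2-hydroxy-3-methoxyphenyl)-1-(3,5-dimethoxyphenyl)-2-(4-methoxyphenyl)ethan-1-ol | COc1ccc(CC(O)(c2cc(OC)cc(OC)c2)c2cc(Br)cc(OC)c2O)cc1 | intermediate
21 | 4-bromo-2-[1-(3,5-dimethoxyphenyl)-2-(4-methoxyphenyl)ethenyl]-6-methoxyphenol (E/Z mixture) | COc1ccc(C=C(c2cc(OC)cc(OC)c2)c2cc(Br)cc(OC)c2O)cc1 | intermediate
22 | (2S,3S)-5-bromo-3-(3,5-dimethoxyphenyl)-7-methoxy-2-(4-methoxyphenyl)-2,3-dihydro-1-benzofuran | COc1ccc([C@H]2Oc3c(OC)cc(Br)cc3[C@@H]2c2cc(OC)cc(OC)c2)cc1 | intermediate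
23 | tributyl(vinyl)stannane | C=C[Sn](CCCC)(CCCC)CCCC | starting material
24 | (2S,3S)-3-(3,5-dimethoxyphenyl)-5-ethenyl-7-methoxy-2-(4-methoxyphenyl)-2,3-dihydro-1-benzofuran | COc1ccc([C@H]2Oc3c(OC)cc(C=C)cc3[C@@H]2c2cc(OC)cc(OC)c2)cc1 | intermediate
25 | (2S,3S)-3-(3,5-dimethoxyphenyl)-7-methoxy-2-(4-methoxyphenyl)-5-[(E)-2-{(2R,3R)-3-[(2S,3S)-3-(3,5-dimethoxyphenyl)-6-methoxy-2-(4-methoxyphenyl)-2,3-dihydro-1-benzofuran-4-yl]-2-(4-methoxyphenyl)-2,3-dihydro-1-benzofuran-6-yl}ethenyl]-2,3-dihydro-1-benzofuran (nonamethyl ether of the target) | COc1ccc([C@H]2Oc3c(OC)cc(/C=C/c4ccc5c(c4)O[C@@H](c4ccc(OC)cc4)[C@@H]5c4cc(OC)cc5c4[C@H](c4cc(OC)cc(OC)c4)[C@@H](c4ccc(OC)cc4)O5)cc3[C@@H]2c2cc(OC)cc(OC)c2)cc1 | intermediate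
26 | CNP0265934.1 (ring A 2S,3S; ring B 2R,3R; ring C 2S,3S; E-alkene; nine free OH) | Oc1ccc([C@H]2Oc3c(O)cc(/C=C/c4ccc5c(c4)O[C@@H](c4ccc(O)cc4)[C@@H]5c4cc(O)cc5c4[C@H](c4cc(O)cc(O)c4)[C@@H](c4ccc(O)cc4)O5)cc3[C@@H]2c2cc(O)cc(O)c2)cc1 | target

**Totals**
- Total step count: 14.
- Longest linear sequence: 9 steps (steps 1–7, then 13 and 14).

**Three steps most likely to fail**

Step 3, the new acid-catalysed cyclisation. The same reaction recurs in steps 7 and 11, so this is the first place it is tested; step 7 is its hardest case. Likely failure modes are low enantioselectivity in the protonation, or erosion of ee by reversible ring opening. The fallback uses the known Rh(II)-catalysed enantioselective C–H insertion of a donor/donor carbene; it sets out from 3 and comes back at 7. Ketone 3 is O-alkylated with 4-methoxybenzyl chloride (K2CO3, DMF) to the aryl benzyl ether F1. Condensation with hydrazine hydrate (cat. AcOH, n-BuOH, 110 °C; forcing because the ketone is di-ortho-substituted) gives the hydrazone F2. MnO2 oxidises F2 to the diaryldiazomethane F3, which is treated without isolation with Rh2(PTAD)4 (whichever enantiomer gives 3S). Insertion into the benzylic ether C–H bond gives the cis-dihydrobenzofuran F4. Brief TFA in CH2Cl2 then epimerises C2 through reversible ring opening and gives the trans compound 7.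

Step 4, the aryllithium addition. Br/Li exchange next to the crowded C3 centre and addition to a phenolate-bearing aldehyde that carries its own aryl bromide may give protonated or scrambled material. The fallback replaces the organolithium by a catalytic boron route; it sets out from 7 and comes back at 11. Miyaura borylation of 7 (B2pin2, PdCl2(dppf), KOAc, dioxane, 90 °C) gives the pinacol boronate F5. Rh(I)-catalysed 1,2-addition of F5 to aldehyde 8 ([Rh(cod)Cl]2, KOH, dioxane/H2O, 80 °C) tolerates the free phenol and the aryl bromide and gives 11.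

Step 14, the ninefold demethylation. Nine ethers must be cleaved in the presence of three acid-labile 2-aryl-dihydrobenzofurans and an electron-rich stilbene that can undergo Friedel–Crafts chemistry. The fallback deprotects the two halves before the union and carries acetates; it sets out from 22 and 15 and comes back at 26. BCl3/n-Bu4NI on 22 gives the tetraphenol F6, and on 15 gives the pentaphenol F7; neither fragment has a stilbene. Ac2O/pyridine converts these to the tetraacetate F8 and the pentaacetate F9. Stille vinylation of F8 with 23 gives the vinyl tetraacetate F10. Heck coupling of F10 with F9 (Pd(OAc)2, P(o-tol)3, Et3N, DMF) gives the nonaacetate F11. K2CO3 in MeOH at 0 °C → rt then releases 26.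

**Further compounds**
F1 | step 3 | (2-bromo-4-methoxy-6-[(4-methoxyphenyl)methoxy]phenyl)(3,5-dimethoxyphenyl)methanone | COc1ccc(COc2cc(OC)cc(Br)c2C(=O)c2cc(OC)cc(OC)c2)cc1
F2 | step 3 | hydrazone of F1 | COc1ccc(COc2cc(OC)cc(Br)c2C(=NN)c2cc(OC)cc(OC)c2)cc1
F3 | step 3 | 1-bromo-2-[diazo(3,5-dimethoxyphenyl)methyl]-5-methoxy-3-[(4-methoxyphenyl)methoxy]benzene | COc1ccc(COc2cc(OC)cc(Br)c2C(=[N+]=[N-])c2cc(OC)cc(OC)c2)cc1
F4 | step 3 | (2R,3S)-4-bromo-3-(3,5-dimethoxyphenyl)-6-methoxy-2-(4-methoxyphenyl)-2,3-dihydro-1-benzofuran (cis) | Brc1cc(OC)cc2c1[C@H](c1cc(OC)cc(OC)c1)[C@H](c1ccc(OC)cc1)O2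
F5 | step 4 | 2-[(2S,3S)-3-(3,5-dimethoxyphenyl)-6-methoxy-2-(4-methoxyphenyl)-2,3-dihydro-1-benzofuran-4-yl]-4,4,5,5-tetramethyl-1,3,2-dioxaborolane | CC1(C)OB(OC1(C)C)c1cc(OC)cc2c1[C@H](c1cc(OC)cc(OC)c1)[C@@H](c1ccc(OC)cc1)O2
F6 | step 14 | (2S,3S)-5-bromo-3-(3,5-dihydroxyphenyl)-2-(4-hydroxyphenyl)-2,3-dihydro-1-benzofuran-7-ol | Oc1ccc([C@H]2Oc3c(O)cc(Br)cc3[C@@H]2c2cc(O)cc(O)c2)cc1
F7 | step 14 | (2R,3R)-6-bromo-3-[(2S,3S)-3-(3,5-dihydroxyphenyl)-6-hydroxy-2-(4-hydroxyphenyl)-2,3-dihydro-1-benzofuran-4-yl]-2-(4-hydroxyphenyl)-2,3-dihydro-1-benzofuran | Brc1ccc2c(c1)O[C@@H](c1ccc(O)cc1)[C@@H]2c1cc(O)cc2c1[C@H](c1cc(O)cc(O)c1)[C@@H](c1ccc(O)cc1)O2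
F8 | step 14 | tetraacetate of F6 | CC(=O)Oc1ccc([C@H]2Oc3c(OC(C)=O)cc(Br)cc3[C@@H]2c2cc(OC(C)=O)cc(OC(C)=O)c2)cc1
F9 | step 14 | pentaacetate of F7 | Brc1ccc2c(c1)O[C@@H](c1ccc(OC(C)=O)cc1)[C@@H]2c1cc(OC(C)=O)cc2c1[C@H](c1cc(OC(C)=O)cc(OC(C)=O)c1)[C@@H](c1ccc(OC(C)=O)cc1)O2
F10 | step 14 | 5-ethenyl analogue of F8 (vinyl tetraacetate) | CC(=O)Oc1ccc([C@H]2Oc3c(OC(C)=O)cc(C=C)cc3[C@@H]2c2cc(OC(C)=O)cc(OC(C)=O)c2)cc1
F11 | step 14 | nonaacetate of the target | CC(=O)Oc1ccc([C@H]2Oc3c(OC(C)=O)cc(/C=C/c4ccc5c(c4)O[C@@H](c4ccc(OC(C)=O)cc4)[C@@H]5c4cc(OC(C)=O)cc5c4[C@H](c4cc(OC(C)=O)cc(OC(C)=O)c4)[C@@H](c4ccc(OC(C)=O)cc4)O5)cc3[C@@H]2c2cc(OC(C)=O)cc(OC(C)=O)c2)cc1
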